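## Structural features

The target is a methyl prostanoate (C1 ester carbon to C20) whose only ring is the cyclopentenone C8–C12: C9 is the ketone, C10 carries iodine, C10=C11 is the enone alkene and C12 is a fully substituted allylic carbinol. C12 bears the (Z)-oct-2-enyl chain C13–C20, and C8 bears C7, an acetoxy methine that runs through the Z alkene C5=C6 to the ester at C1. The three stereocentres C7 (S), C8 (R) and C12 (S) are contiguous: C7 and C8 stand in an anti-aldol relationship, and the C7 chain on C8 is trans to the octenyl chain and cis to the C12 hydroxyl. Fragile groups are the β-acetoxy ketone (C7–OAc with C8–H), which loses acetate under base; the γ-hydroxy enone, which can eliminate or undergo retro-aldol cleavage; the epimerisable C8; two Z alkenes; a light-sensitive iodoenone; and a tertiary alcohol homoallylic to C14=C15 that could cyclise onto an iodine-activated alkene. The real difficulty is C12, a quaternary carbinol that must be set as one enantiomer with no neighbouring stereocentre to help, and that must then relay its configuration to C8 and C7 on a ring prone to elimination. The key step uses the fact that C12 is bonded to C11: drawn as a C11 aldehyde and a C12 ketone, the two are carbonyl carbons of like polarity, so an acyl-anion (carbene) catalyst can join them and close ring C8–C12 in one operation, with C13–C14 carried as an inert acetal. The keto-aldehyde, the ketol and the three alternative key-step products were checked atom by atom and centre by centre against the target and are consistent, so no structure is altered. Two things are changed in the plan: how the keto-aldehyde is made (no Lewis acid near the acetal, no 1,2- versus 1,4-addition question), and the order of the last two steps (iodination before desilylation).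

## Logic of the disconnections

28 ⇒ 27 ⇒ 26. The silicon–oxygen bond at C12 is removed last and the C10–I bond just before it. Iodination is placed on the silyl ether because a free homoallylic alcohol at C12 could be captured by an iodine-activated C14=C15 bond. Silyl removal is then an acidic fluoride step that the β-acetoxy ketone tolerates. This strips the halogen and leaves a plain enone. The forward iodination must choose the enone α-carbon over two Z alkenes, and the desilylation must stay non-basic.

26 ⇒ 25 ⇒ 17 + 23. The acetyl C–O bond at C7 and then the C7–C8 bond are cut (aldol). This splits the molecule into a ring fragment (C8–C20) and a chain fragment (C1–C7) and removes two stereocentres at once. The forward step asks the dienolate 24 to react on the face anti to the octenyl chain, through a closed transition state that gives the anti relationship, without losing the C12 silyloxy group; 23 must keep its Z geometry.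

23 ⇒ 22 ⇒ 21 ⇒ 20 ⇒ 18. The chain fragment is reduced to the alcohol level at C7, the Z alkene to an alkyne, the ester to the acid, and the C6–C7 bond is cut (acetylide plus a one-carbon electrophile). Z geometry then comes from a syn hydrogenation and not from an equilibrium. The oxidation to 23 must not isomerise the alkene.

17 ⇒ 14 + 15; 14 ⇒ 13. The C14=C15 bond is cut (Wittig through 16) and the aldehyde is returned to its acetal. C15–C20 then comes from a commercial salt and the ring fragment shrinks to C8–C14. The alkene is introduced only after the ring oxidation, so that C9 is the sole allylic methylene when 12 is oxidised. The forward olefination must be Z-selective and tolerate an enone and a β-silyloxy aldehyde; the hydrolysis must spare the silyl ether.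

13 ⇒ 12 ⇒ 11 ⇒ 9 ⇒ 8. The C9 carbonyl is removed (retro C–H oxidation), the C10=C11 alkene is traced to the enol triflate of a C11 ketone, and the silyl ether to the free ketol. This is the 1,3-carbonyl shift that the ring closure makes necessary. Enolisation can only go towards C10 because C12 has no hydrogen. The oxidation must put oxygen on C9 and not, with allylic shift, on C11.

8 ⇒ 7 (key). The C11–C12 bond is cut. Ring and stereocentre both disappear and an achiral open-chain keto-aldehyde remains. The forward step needs enantioface selection at an aliphatic ketone, benzoin rather than aldol reactivity, and a base weak enough to leave the β-keto acetal alone.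

7 ⇒ 5 ⇒ 2 + 3 ⇒ 1. The aldehyde is traced to a terminal alkene (ozonolysis through 6), the ketone to an N-methoxy-N-methylamide and a Grignard reagent (through 4), and the amide to the commercial ester. Each bond is formed with unambiguous regiochemistry, and no Lewis acid meets the acetal. The Grignard reagent must add to the amide rather than deprotonate the CH2 between carbonyl and acetal, and the ozonide must be reduced under neutral conditions.

## Other disconnections considered

Alternative 1: The ring is cut at C8–C9 and traced to (−)-quinic acid A1, whose carboxyl-bearing carbinol carbon becomes C12.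
- Forward key step: NaIO4 cleaves the cis-diol of a silyl-protected cyclohexane made from A1, and in the same flask the proline antipode that gives the drawn diastereomer closes the dialdehyde, through the enamine of the unbranched aldehyde, to the cyclopentane carbaldehyde A2.
- In its favour: C12 comes from the chiral pool, so its absolute configuration does not depend on catalyst development. On this point the alternative is better than the chosen plan. C8 is formed in the ring closure with the formyl group trans to the C13 chain, C7 arrives at the aldehyde level ready for a C1–C6 alkenyl nucleophile, and the C10 oxygen is a built-in handle for the later unsaturation and halogen.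
- Against it here: A1 has oxygen on almost every ring carbon, so most of the route would be protecting-group and redox work. That includes turning the neopentyl-type carboxyl carbon into C13 and alkynylating there, oxidising C9, converting the C10 oxygen into the iodoalkene and semihydrogenating the alkyne. The C7 configuration would rest on addition to an α-branched β-hydroxy aldehyde that dehydrates easily. The aldol must also choose the right enamine, since the α-silyloxy aldehyde can enolise too.
- Comparison: on structure it secures C12 and C8 more firmly. On mechanism the enamine aldol is as well founded as the benzoin closure and equal in ring-forming reliability. On step economy it is clearly worse, with an estimated longest line well above the fourteen steps of the chosen plan.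

Alternative 2: The cut is C9–C10.
- Forward key step: [Rh(dppe)]2(BF4)2, a cationic monovalent rhodium precatalyst, activates the C9 formyl C–H bond of an acyclic 4-alkynal and adds it trans across the C10≡C11 triple bond to give the silylated cyclopentenone A3.
- In its favour: the enone appears with the C9 carbonyl and the C10=C11 alkene already in place, so no carbonyl shift is needed; the chosen plan spends three steps on this, and here the alternative is better. The C10 silyl group allows ipso-iododesilylation, which fixes the halogen position without electrophilic iodine acting on the enone in the presence of Z alkenes; this is also better. All three stereocentres are set before ring closure, so no late aldol selectivity is required.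
- Against it here: the substrate is an α-branched aldehyde with silyloxy groups β on both sides (C7 and C12), prone to epimerisation at C8 and to β-elimination. Building three contiguous acyclic stereocentres, one a tertiary propargylic ether, is a long sequence. Decarbonylation is the typical side path of acyl rhodium hydrides, and this substrate is far more hindered than the simple alkynals for which the trans hydroacylation is established. Both side chains in A3 are truncated, so deprotections, oxidations and two olefinations still follow.
- Comparison: on structure it has the better end-game at C9–C11. On mechanism it is neutral and compatible with silyl ethers but sensitive to steric load, whereas the benzoin closes a small unhindered keto-aldehyde. On step economy it is worse.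

Alternative 3: The bond C8–C12 is traced to a semipinacol shift.
- Forward key step: ZnBr2 or Et2AlCl activates the epoxide of a 1-(oxiranyl)cyclobutanol; the C8–O bond breaks as the ring bond C9–C12 migrates to C8 with inversion there. The product is the cyclopentanone A4, with the C9 ketone, a free C7 hydroxyl and the complete octenyl chain.
- In its favour: C7 and C8 are set stereospecifically from the epoxide, giving an aldol-type array without any enolate. On these two centres the alternative is better than the substrate-controlled aldol of the chosen plan. The C9 ketone is in the right place directly, which is also better, and the C13–C20 chain needs no further work.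
- Against it here: either ring bond of the cyclobutanol could migrate, and the desired migrating carbon C12 carries an electron-withdrawing silyloxy group that lowers its migratory aptitude, so the regiochemistry of the expansion is uncertain. The substrate, an enantiopure cyclobutanol with a quaternary silyloxy carbon next to the carbinol and a defined epoxide, needs a long preparation through strained intermediates. A4 is saturated, so the C10=C11 alkene must still be introduced away from C8, and C6 must be oxidised and olefinated next to a β-hydroxy ketone.
- Comparison: on structure it is the best of the four at C7/C8. On mechanism it is stereospecific but regiochemically less secure than the benzoin closure. On step economy it is about equal at best.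

Key step: step 4

Assumption: the sense of induction at this flexible, fully aliphatic ketone cannot be read safely from a model, so the antipode of the aminoindanol-derived triazolium salt that delivers (R)-8 is taken; both antipodes are accessible from the two enantiomers of cis-1-amino-2-indanol.

## Route

Step 1
Reactants: 1 methyl 3,3-dimethoxypropanoate
Product: 2 N,3,3-trimethoxy-N-methylpropanamide
Conditions: MeNHOMe·HCl, iPrMgCl, THF, −20 °C
Reagents that add atoms: N,O-dimethylhydroxylamine hydrochloride, CNOC.Cl
Why: The chloromagnesium amide formed from the hydroxylamine salt displaces methoxide from the ester (nucleophilic acyl substitution, Weinreb amide formation); the amide resists excess reagent, and the low temperature keeps the CH2 between carbonyl and acetal from enolising and expelling methoxide.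

Step 2
Reactants: 2 N,3,3-trimethoxy-N-methylpropanamide; 3 5-bromopent-1-ene
Product: 5 1,1-dimethoxyoct-7-en-3-one, via pent-4-enylmagnesium bromide 4 (not isolated)
Conditions: Mg, THF, rt; then 2, THF, −10 → 0 °C; aq. NH4Cl
Reagents that add atoms: none
Why: Magnesium insertion gives the primary Grignard reagent, whose addition to the N-methoxy-N-methylamide stops at the five-membered magnesium chelate and releases the ketone only on quench (Weinreb ketone synthesis), so no tertiary alcohol should form; the new ketone carbon is C12 and the alkene CH marks C11.

Step 3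
Reactants: 5 1,1-dimethoxyoct-7-en-3-one
Product: 7 7,7-dimethoxy-5-oxoheptanal, via ozonide 6 (not isolated)
Conditions: O3, CH2Cl2, −78 °C; then PPh3, −78 °C → rt
Reagents that add atoms: ozone, [O-][O+]=O
Why: Ozonolysis cleaves the only C=C bond while ketone and acetal are inert to ozone; reduction of the ozonide by the phosphine under neutral conditions gives the aldehyde without acid that could touch the acetal.

Step 4
Reactants: 7 7,7-dimethoxy-5-oxoheptanal
Product: 8 (R)-2-(2,2-dimethoxyethyl)-2-hydroxycyclopentan-1-one
Conditions: cis-1-amino-2-indanol-derived N-pentafluorophenyl triazolium tetrafluoroborate (10 mol%), Et3N (10 mol%), toluene (0.05 M), rt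
Reagents that add atoms: none
Why: The triazolium salt is deprotonated by the amine to a carbene that adds to the C11 aldehyde, and proton transfer gives the hydroxy-enamine (Breslow intermediate), an acyl-anion equivalent at C11. This nucleophile attacks the C12 ketone within the same molecule, and collapse of the adduct expels the carbene and leaves the α-ketol with the new C11–C12 bond. The closest known reaction type is the chiral triazolium-catalysed intramolecular crossed aldehyde–ketone benzoin reaction that gives five- and six-membered tertiary α-ketols. The one ring formed closes in the 5-exo-trig mode onto the ketone carbonyl. The new stereocentre C12 is controlled by the catalyst alone: the fused indane framework blocks one face of the hydroxy-enamine, and the hydrogen bond from its hydroxyl to the ketone oxygen fixes which enantioface of the ketone is presented, with the acetal arm turned away from the N-aryl group. The step needs umpolung of the aldehyde and not the ketone (secured by the much faster carbene addition to an aldehyde), cyclisation rather than dimerisation (secured by the three-carbon tether and dilution) and benzoin rather than aldol reaction (the only feasible aldol is a six-membered closure through the C13 enol, which a catalytic amount of a weak amine with an acidic N-pentafluorophenyl triazolium salt should not bring about, and the same mildness keeps methanol from being eliminated from the β-keto acetal). The product is a tertiary alcohol and cannot racemise by enolisation.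

Step 5
Reactants: 8 (R)-2-(2,2-dimethoxyethyl)-2-hydroxycyclopentan-1-one
Product: 9 (R)-2-(2,2-dimethoxyethyl)-2-(triethylsilyloxy)cyclopentan-1-one
Conditions: Et3SiCl, imidazole, DMAP (cat.), DMF, rt
Reagents that add atoms: chlorotriethylsilane, CC[Si](Cl)(CC)CC
Why: Silylation of the tertiary ketol oxygen with a chlorosilane and imidazole (nucleophilic catalysis) avoids a silyl triflate, which could ionise the dimethyl acetal; the triethylsilyl group is small enough to go onto a tertiary alcohol and to leave under HF at the end, yet should withstand the base, palladium and oxidation steps in between.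

Step 6
Reactants: 9 (R)-2-(2,2-dimethoxyethyl)-2-(triethylsilyloxy)cyclopentan-1-one
Product: 11 (R)-5-(2,2-dimethoxyethyl)-5-(triethylsilyloxy)cyclopent-1-en-1-yl trifluoromethanesulfonate, via potassium enolate 10 (not isolated)
Conditions: KN(SiMe3)2, THF, −78 °C; then PhNTf2, −78 → 0 °C
Reagents that add atoms: N-phenylbis(trifluoromethanesulfonimide), O=S(=O)(N(c1ccccc1)S(=O)(=O)C(F)(F)F)C(F)(F)F
Why: Deprotonation can occur only at C10 because C12 has no hydrogen, so a single enolate forms and is O-sulfonylated by the triflimide (enol triflate formation); the enolate has no β-leaving group.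

Step 7
Reactants: 11 (R)-5-(2,2-dimethoxyethyl)-5-(triethylsilyloxy)cyclopent-1-en-1-yl trifluoromethanesulfonate
Product: 12 (R)-3-(2,2-dimethoxyethyl)-3-(triethylsilyloxy)cyclopent-1-ene
Conditions: Pd(OAc)2 (5 mol%), PPh3, HCO2H, n-Bu3N, DMF, 60 °C
Reagents that add atoms: none
Why: Zerovalent palladium formed in the flask inserts into the vinyl C–O bond, formate replaces triflate and loses CO2 to give a palladium hydride, and reductive elimination makes the C11–H bond (palladium-catalysed formate reduction of an enol triflate); the silyl ether is not a leaving group for π-allyl formation.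

Step 8
Reactants: 12 (R)-3-(2,2-dimethoxyethyl)-3-(triethylsilyloxy)cyclopent-1-ene
Product: 13 (S)-4-(2,2-dimethoxyethyl)-4-(triethylsilyloxy)cyclopent-2-en-1-one
Conditions: CrO3, 3,5-dimethylpyrazole, CH2Cl2, −20 °C
Reagents that add atoms: chromium trioxide, O=[Cr](=O)=O
Why: Allylic C–H oxidation by the CrO3–3,5-dimethylpyrazole complex converts the only allylic ring methylene, C9, into the enone carbonyl; oxygenation with allylic shift at C11 is disfavoured because C11 is flanked by the quaternary C12, and no chain alkene is present yet (the descriptor changes from R to S only through the priority rules).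

Step 9
Reactants: 13 (S)-4-(2,2-dimethoxyethyl)-4-(triethylsilyloxy)cyclopent-2-en-1-one
Product: 14 (S)-2-[4-oxo-1-(triethylsilyloxy)cyclopent-2-en-1-yl]acetaldehyde
Conditions: PPTS (cat.), acetone/H2O, 40 °C
Reagents that add atoms: water, O
Why: Acid-catalysed acetal hydrolysis with a weak pyridinium acid in wet acetone frees the C14 aldehyde; the hindered tertiary triethylsilyl ether should survive this buffered medium, and brief exposure limits acid-induced loss of silanol from the β-silyloxy aldehyde.

Step 10
Reactants: 14 (S)-2-[4-oxo-1-(triethylsilyloxy)cyclopent-2-en-1-yl]acetaldehyde; 15 hexyltriphenylphosphonium bromide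
Product: 17 (S)-4-[(Z)-oct-2-en-1-yl]-4-(triethylsilyloxy)cyclopent-2-en-1-one, via hexylidenetriphenylphosphorane 16 (not isolated)
Conditions: NaN(SiMe3)2 (slight deficit), THF, 0 °C; then 14, −78 → −30 °C
Reagents that add atoms: none
Why: The salt-free unstabilised ylide adds to the aldehyde at −78 °C through the kinetically preferred cis-oxaphosphetane and gives the Z alkene C14=C15 (Wittig reaction); the aldehyde is far more electrophilic than the enone carbonyl, and a slight deficit of base at low temperature limits enolisation and loss of silanol.

Step 11
Reactants: 18 hex-5-ynoic acid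
Product: 20 7-hydroxyhept-5-ynoic acid, via dilithio hex-5-ynoate 19 (not isolated)
Conditions: n-BuLi (2.1 equiv), THF, −78 → 0 °C; (CH2O)n, 0 °C → rt; aq. HCl
Reagents that add atoms: paraformaldehyde (formaldehyde unit), C=O
Why: Two equivalents of base give the carboxylate–acetylide dianion, whose sp carbanion adds to formaldehyde released from the polymer (acetylide addition to an aldehyde); the lithium carboxylate is inert at low temperature.

Step 12
Reactants: 20 7-hydroxyhept-5-ynoic acid
Product: 21 methyl 7-hydroxyhept-5-ynoate
Conditions: MeOH, H2SO4 (cat.), rt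
Reagents that add atoms: methanol, CO
Why: Acid-catalysed Fischer esterification in methanol converts the acid into the methyl ester; the primary propargylic alcohol does not react under these conditions.

Step 13
Reactants: 21 methyl 7-hydroxyhept-5-ynoate
Product: 22 methyl (Z)-7-hydroxyhept-5-enoate
Conditions: H2 (1 atm), Pd/CaCO3 poisoned with Pb(OAc)2, quinoline, EtOAc, rt
Reagents that add atoms: none
Why: Syn delivery of hydrogen on the poisoned palladium surface stops at the alkene and fixes the Z geometry of C5=C6 (alkyne semihydrogenation).

Step 14
Reactants: 22 methyl (Z)-7-hydroxyhept-5-enoate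
Product: 23 methyl (Z)-7-oxohept-5-enoate
Conditions: TEMPO (cat.), PhI(OAc)2, CH2Cl2, rt; NaHCO3 wash; used at once
Reagents that add atoms: none
Why: The oxoammonium species generated from TEMPO oxidises the allylic alcohol to the enal under nearly neutral conditions that should not equilibrate the Z alkene (nitroxyl-catalysed alcohol oxidation); the enal is used immediately because Z-enals isomerise on storage.

Step 15
Reactants: 17 (S)-4-[(Z)-oct-2-en-1-yl]-4-(triethylsilyloxy)cyclopent-2-en-1-one; 23 methyl (Z)-7-oxohept-5-enoate
Product: 25 methyl (5Z,7S)-7-hydroxy-7-[(1R,5R)-5-[(Z)-oct-2-en-1-yl]-2-oxo-5-(triethylsilyloxy)cyclopent-3-en-1-yl]hept-5-enoate, via lithium dienolate 24 (not isolated)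
Conditions: LiN(iPr)2, THF, −78 °C; then 23, −78 °C; AcOH, −78 °C
Reagents that add atoms: none
Why: The amide base removes the C8 proton, the only enolisable one since C12 is quaternary, and the cross-conjugated lithium dienolate adds to the aldehyde through a chair Zimmerman–Traxler transition state (aldol addition). The ring-locked (E)-enolate with the alkenyl group equatorial gives the 7,8-anti relationship (7S); attack on the face that carries the silyloxy oxygen (first atom smaller than CH2, silyl group turned outward), anti to the octenyl chain, sets C8 with the two carbon chains trans. The cold acidic quench guards against retro-aldol cleavage and silanolate loss.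

Step 16
Reactants: 25 methyl (5Z,7S)-7-hydroxy-7-[(1R,5R)-5-[(Z)-oct-2-en-1-yl]-2-oxo-5-(triethylsilyloxy)cyclopent-3-en-1-yl]hept-5-enoate
Product: 26 methyl (5Z,7S)-7-acetoxy-7-[(1R,5R)-5-[(Z)-oct-2-en-1-yl]-2-oxo-5-(triethylsilyloxy)cyclopent-3-en-1-yl]hept-5-enoate
Conditions: Ac2O, pyridine, DMAP (cat.), CH2Cl2, 0 °C
Reagents that add atoms: acetic anhydride, CC(=O)OC(C)=O
Why: Acylation of the secondary allylic alcohol by the anhydride with pyridine leaves the C7 configuration untouched; the mild base at 0 °C should not trigger E1cB loss of acetate from the β-acetoxy ketone.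

Step 17
Reactants: 26 methyl (5Z,7S)-7-acetoxy-7-[(1R,5R)-5-[(Z)-oct-2-en-1-yl]-2-oxo-5-(triethylsilyloxy)cyclopent-3-en-1-yl]hept-5-enoate
Product: 27 methyl (5Z,7S)-7-acetoxy-7-[(1R,5S)-3-iodo-5-[(Z)-oct-2-en-1-yl]-2-oxo-5-(triethylsilyloxy)cyclopent-3-en-1-yl]hept-5-enoate
Conditions: I2, pyridine, CH2Cl2, 0 °C → rt, dark
Reagents that add atoms: iodine, II
Why: Pyridine adds reversibly to C11 of the enone, the resulting enolate is iodinated at C10 and pyridine is expelled (α-iodination of an enone by addition–elimination). The C12 oxygen is still silylated, so it cannot cyclise onto an iodine-activated C14=C15 bond, and working cold in the dark limits iodine-atom isomerisation of the Z alkenes.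

Step 18
Reactants: 27 methyl (5Z,7S)-7-acetoxy-7-[(1R,5S)-3-iodo-5-[(Z)-oct-2-en-1-yl]-2-oxo-5-(triethylsilyloxy)cyclopent-3-en-1-yl]hept-5-enoate
Product: 28 7-acetoxy-7,8-dihydroiodovulone I, methyl (5Z,7S)-7-acetoxy-7-[(1R,5S)-5-hydroxy-3-iodo-5-[(Z)-oct-2-en-1-yl]-2-oxocyclopent-3-en-1-yl]hept-5-enoate
Conditions: HF·pyridine, pyridine, THF, 0 °C → rt
Reagents that add atoms: none
Why: Fluoride attacks silicon and cleaves the tertiary triethylsilyl ether under acidic conditions in which the β-acetoxy ketone, both esters and the iodoenone should be stable (fluoride desilylation); no stereocentre is touched.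

## Compound list

1 | methyl 3,3-dimethoxypropanoate | COC(OC)CC(=O)OC | starting material
2 | N,3,3-trimethoxy-N-methylpropanamide | COC(OC)CC(=O)N(C)OC | intermediate
3 | 5-bromopent-1-ene | C=CCCCBr | starting material
4 | pent-4-enylmagnesium bromide | C=CCCC[Mg]Br | intermediate (not isolated)
5 | 1,1-dimethoxyoct-7-en-3-one | COC(OC)CC(=O)CCCC=C | intermediate
6 | 1,1-dimethoxy-6-(1,2,4-trioxolan-3-yl)hexan-3-one (ozonide) | COC(OC)CC(=O)CCCC1OCOO1 | intermediate (not isolated)
7 | 7,7-dimethoxy-5-oxoheptanal | COC(OC)CC(=O)CCCC=O | intermediate
8 | (R)-2-(2,2-dimethoxyethyl)-2-hydroxycyclopentan-1-one | COC(OC)C[C@@]1(O)C(=O)CCC1 | intermediate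
9 | (R)-2-(2,2-dimethoxyethyl)-2-(triethylsilyloxy)cyclopentan-1-one | COC(OC)C[C@@]1(O[Si](CC)(CC)CC)C(=O)CCC1 | intermediate
10 | potassium (R)-5-(2,2-dimethoxyethyl)-5-(triethylsilyloxy)cyclopent-1-en-1-olate | COC(OC)C[C@@]1(O[Si](CC)(CC)CC)C([O-])=CCC1.[K+] | intermediate (not isolated)
11 | (R)-5-(2,2-dimethoxyethyl)-5-(triethylsilyloxy)cyclopent-1-en-1-yl trifluoromethanesulfonate | COC(OC)C[C@@]1(O[Si](CC)(CC)CC)C(OS(=O)(=O)C(F)(F)F)=CCC1 | intermediate
12 | (R)-3-(2,2-dimethoxyethyl)-3-(triethylsilyloxy)cyclopent-1-ene | COC(OC)C[C@@]1(O[Si](CC)(CC)CC)C=CCC1 | intermediate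
13 | (S)-4-(2,2-dimethoxyethyl)-4-(triethylsilyloxy)cyclopent-2-en-1-one | COC(OC)C[C@@]1(O[Si](CC)(CC)CC)C=CC(=O)C1 | intermediate
14 | (S)-2-[4-oxo-1-(triethylsilyloxy)cyclopent-2-en-1-yl]acetaldehyde | O=CC[C@@]1(O[Si](CC)(CC)CC)C=CC(=O)C1 | intermediate
15 | hexyltriphenylphosphonium bromide | CCCCCC[P+](c1ccccc1)(c1ccccc1)c1ccccc1.[Br-] | starting material
16 | hexylidenetriphenylphosphorane | CCCCCC=P(c1ccccc1)(c1ccccc1)c1ccccc1 | intermediate (not isolated)
17 | (S)-4-[(Z)-oct-2-en-1-yl]-4-(triethylsilyloxy)cyclopent-2-en-1-one | CCCCC/C=C\C[C@@]1(O[Si](CC)(CC)CC)C=CC(=O)C1 | intermediate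
18 | hex-5-ynoic acid | C#CCCCC(=O)O | starting material
19 | dilithio hex-5-ynoate (lithium 6-lithiohex-5-ynoate) | [Li+].[Li+].[C-]#CCCCC(=O)[O-] | intermediate (not isolated)
20 | 7-hydroxyhept-5-ynoic acid | OCC#CCCCC(=O)O | intermediate
21 | methyl 7-hydroxyhept-5-ynoate | OCC#CCCCC(=O)OC | intermediate
22 | methyl (Z)-7-hydroxyhept-5-enoate | OC/C=C\CCCC(=O)OC | intermediate
23 | methyl (Z)-7-oxohept-5-enoate | O=C/C=C\CCCC(=O)OC | intermediate
24 | lithium (R)-3-[(Z)-oct-2-en-1-yl]-3-(triethylsilyloxy)cyclopenta-1,4-dien-1-olate | CCCCC/C=C\C[C@@]1(O[Si](CC)(CC)CC)C=CC([O-])=C1.[Li+] | intermediate (not isolated)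
25 | methyl (5Z,7S)-7-hydroxy-7-[(1R,5R)-5-[(Z)-oct-2-en-1-yl]-2-oxo-5-(triethylsilyloxy)cyclopent-3-en-1-yl]hept-5-enoate | CCCCC/C=C\C[C@@]1(O[Si](CC)(CC)CC)C=CC(=O)[C@@H]1[C@H](/C=C\CCCC(=O)OC)O | intermediate
26 | methyl (5Z,7S)-7-acetoxy-7-[(1R,5R)-5-[(Z)-oct-2-en-1-yl]-2-oxo-5-(triethylsilyloxy)cyclopent-3-en-1-yl]hept-5-enoate | CCCCC/C=C\C[C@@]1(O[Si](CC)(CC)CC)C=CC(=O)[C@@H]1[C@H](/C=C\CCCC(=O)OC)OC(C)=O | intermediate
27 | methyl (5Z,7S)-7-acetoxy-7-[(1R,5S)-3-iodo-5-[(Z)-oct-2-en-1-yl]-2-oxo-5-(triethylsilyloxy)cyclopent-3-en-1-yl]hept-5-enoate | CCCCC/C=C\C[C@@]1(O[Si](CC)(CC)CC)C=C(I)C(=O)[C@@H]1[C@H](/C=C\CCCC(=O)OC)OC(C)=O | intermediate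
28 | 7-acetoxy-7,8-dihydroiodovulone I, methyl (5Z,7S)-7-acetoxy-7-[(1R,5S)-5-hydroxy-3-iodo-5-[(Z)-oct-2-en-1-yl]-2-oxocyclopent-3-en-1-yl]hept-5-enoate | CCCCC/C=C\C[C@@]1(O)C=C(I)C(=O)[C@@H]1[C@H](/C=C\CCCC(=O)OC)OC(C)=O | target

## Step count and least certain steps

Total step count: 18 (14 in the main line, 4 for the enal 23). Longest linear sequence: 14 steps (steps 1–10 and 15–18, from 1 to 28).

Step 4 (key step). Most likely to go wrong: weak enantioface discrimination, because the ketone is flanked by two methylene groups on a flexible tether. Competing six-membered aldol closure through enolisation at C13, or loss of methanol from the β-keto acetal, becomes likely if a stronger base is needed to turn the catalyst over.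
Fallback, setting out from 7 and returning at 8:
- Close the ring without induction using an achiral thiazolium salt (3-benzyl-5-(2-hydroxyethyl)-4-methylthiazolium chloride, Et3N, EtOH, 60 °C) to give racemic 2-(2,2-dimethoxyethyl)-2-hydroxycyclopentan-1-one F1.
- Acylate the tertiary hydroxyl with (1S)-camphanic chloride (DMAP, Et3N, CH2Cl2, reflux) and separate the diastereomeric esters by chromatography or crystallisation. This gives (R)-1-(2,2-dimethoxyethyl)-2-oxocyclopentyl (1S,4R)-camphanate F2.
- Methanolysis (K2CO3, MeOH, 0 °C) comes back to the route at 8.

Step 8. Most likely to go wrong: oxygenation with allylic shift (oxygen ending at C11), or slow, incomplete oxidation of a cyclopentene methylene next to a crowded ring carbon.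
Fallback, setting out from 9 and returning at 13 (a 1,3-carbonyl shift that needs neither step 6 nor step 7):
- LiN(iPr)2 and Me3SiCl (THF, −78 °C) give the enol ether (R)-{[5-(2,2-dimethoxyethyl)-5-(triethylsilyloxy)cyclopent-1-en-1-yl]oxy}trimethylsilane F3.
- Pd(OAc)2 in MeCN (Saegusa–Ito oxidation) gives (R)-5-(2,2-dimethoxyethyl)-5-(triethylsilyloxy)cyclopent-2-en-1-one F4.
- H2O2, NaOH, MeOH, 0 °C gives the epoxy ketone (3R)-3-(2,2-dimethoxyethyl)-3-(triethylsilyloxy)-6-oxabicyclo[3.1.0]hexan-2-one F5.
- N2H4·H2O with catalytic AcOH in MeOH (Wharton rearrangement) gives (4R)-4-(2,2-dimethoxyethyl)-4-(triethylsilyloxy)cyclopent-2-en-1-ol F6 as a mixture at C1.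
- MnO2 in CH2Cl2 comes back at 13.
- F4 is also the regioisomer that a shifted allylic oxidation would give, so such material from step 8 can enter here.

Step 10. Most likely to go wrong: base-induced loss of silanol from the β-silyloxy aldehyde, which would give a fully conjugated dienal; enolisation at C8 with expulsion of the C12 oxygen; or attack of the ylide on the enone carbonyl.
Fallback, setting out from 13 and returning at 17 (the ketone is masked as an alcohol during hydrolysis and olefination):
- NaBH4, CeCl3·7H2O, MeOH, −78 °C (Luche reduction) gives the allylic alcohol (4R)-4-(2,2-dimethoxyethyl)-4-(triethylsilyloxy)cyclopent-2-en-1-ol F6, the compound also met in the fallback to step 8.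
- PPTS in wet acetone gives 2-[(1R)-4-hydroxy-1-(triethylsilyloxy)cyclopent-2-en-1-yl]acetaldehyde F7, held by the cis epimer as its bicyclic lactol.
- An excess of ylide 16 (THF, −78 °C → rt) gives (4S)-4-[(Z)-oct-2-en-1-yl]-4-(triethylsilyloxy)cyclopent-2-en-1-ol F8.
- MnO2 in CH2Cl2 comes back at 17.

Step 15. Most likely to go wrong: modest discrimination between anti and syn addition at C7, because the closed transition state of a cyclopentenone enolate distinguishes only weakly between alkenyl and hydrogen. Lesser risks are facial leakage at C8 and partial Z to E isomerisation of 23 before it reacts.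
Fallback, setting out from 17 and 23 and returning at 26 (C7 is corrected by substitution instead of by the C–C bond formation):
- The aldol is kept, and the separated syn adduct, methyl (5Z,7R)-7-hydroxy-7-[(1R,5R)-5-[(Z)-oct-2-en-1-yl]-2-oxo-5-(triethylsilyloxy)cyclopent-3-en-1-yl]hept-5-enoate F9, is treated with PPh3, DIAD and AcOH in toluene at 0 °C (Mitsunobu inversion).
- This gives the acetate with inverted C7 and so comes back at 26.

Step 17. Most likely to go wrong: iodine acting on the two Z alkenes (geometric isomerisation, or capture of an activated alkene by the C7 acetate or the ester carbonyl); slow addition of pyridine to the hindered C11; or pyridine-induced loss of acetate.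
Fallback, setting out from 13 and returning at 27 (the halogen is introduced before any chain alkene exists):
- I2, pyridine, CH2Cl2 gives (S)-4-(2,2-dimethoxyethyl)-2-iodo-4-(triethylsilyloxy)cyclopent-2-en-1-one F10.
- PPTS in wet acetone gives (S)-2-[3-iodo-4-oxo-1-(triethylsilyloxy)cyclopent-2-en-1-yl]acetaldehyde F11.
- Ylide 16 at −78 °C gives (S)-2-iodo-4-[(Z)-oct-2-en-1-yl]-4-(triethylsilyloxy)cyclopent-2-en-1-one F12.
- LiN(iPr)2, then 23 at −78 °C, gives methyl (5Z,7S)-7-hydroxy-7-[(1R,5S)-3-iodo-5-[(Z)-oct-2-en-1-yl]-2-oxo-5-(triethylsilyloxy)cyclopent-3-en-1-yl]hept-5-enoate F13.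
- Ac2O and pyridine come back at 27.

## Further compounds

F1 | step 4 | racemic 2-(2,2-dimethoxyethyl)-2-hydroxycyclopentan-1-one | COC(OC)CC1(O)C(=O)CCC1
F2 | step 4 | (R)-1-(2,2-dimethoxyethyl)-2-oxocyclopentyl (1S,4R)-4,7,7-trimethyl-3-oxo-2-oxabicyclo[2.2.1]heptane-1-carboxylate | COC(OC)C[C@@]1(OC(=O)[C@@]23CC[C@@](C)(C(=O)O2)C3(C)C)C(=O)CCC1
F3 | step 8 | (R)-{[5-(2,2-dimethoxyethyl)-5-(triethylsilyloxy)cyclopent-1-en-1-yl]oxy}trimethylsilane | COC(OC)C[C@@]1(O[Si](CC)(CC)CC)C(O[Si](C)(C)C)=CCC1
F4 | step 8 | (R)-5-(2,2-dimethoxyethyl)-5-(triethylsilyloxy)cyclopent-2-en-1-one | COC(OC)C[C@@]1(O[Si](CC)(CC)CC)C(=O)C=CC1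
F5 | step 8 | (3R)-3-(2,2-dimethoxyethyl)-3-(triethylsilyloxy)-6-oxabicyclo[3.1.0]hexan-2-one, mixture of epoxide faces | COC(OC)C[C@@]1(O[Si](CC)(CC)CC)C(=O)C2OC2C1
F6 | step 8 | (4R)-4-(2,2-dimethoxyethyl)-4-(triethylsilyloxy)cyclopent-2-en-1-ol, mixture at C1 | COC(OC)C[C@@]1(O[Si](CC)(CC)CC)C=CC(O)C1
F7 | step 10 | 2-[(1R)-4-hydroxy-1-(triethylsilyloxy)cyclopent-2-en-1-yl]acetaldehyde, mixture at C4 | O=CC[C@@]1(O[Si](CC)(CC)CC)C=CC(O)C1
F8 | step 10 | (4S)-4-[(Z)-oct-2-en-1-yl]-4-(triethylsilyloxy)cyclopent-2-en-1-ol, mixture at C1 | CCCCC/C=C\C[C@@]1(O[Si](CC)(CC)CC)C=CC(O)C1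
F9 | step 15 | methyl (5Z,7R)-7-hydroxy-7-[(1R,5R)-5-[(Z)-oct-2-en-1-yl]-2-oxo-5-(triethylsilyloxy)cyclopent-3-en-1-yl]hept-5-enoate | CCCCC/C=C\C[C@@]1(O[Si](CC)(CC)CC)C=CC(=O)[C@@H]1[C@@H](/C=C\CCCC(=O)OC)O
F10 | step 17 | (S)-4-(2,2-dimethoxyethyl)-2-iodo-4-(triethylsilyloxy)cyclopent-2-en-1-one | COC(OC)C[C@@]1(O[Si](CC)(CC)CC)C=C(I)C(=O)C1
F11 | step 17 | (S)-2-[3-iodo-4-oxo-1-(triethylsilyloxy)cyclopent-2-en-1-yl]acetaldehyde | O=CC[C@@]1(O[Si](CC)(CC)CC)C=C(I)C(=O)C1
F12 | step 17 | (S)-2-iodo-4-[(Z)-oct-2-en-1-yl]-4-(triethylsilyloxy)cyclopent-2-en-1-one | CCCCC/C=C\C[C@@]1(O[Si](CC)(CC)CC)C=C(I)C(=O)C1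
F13 | step 17 | methyl (5Z,7S)-7-hydroxy-7-[(1R,5S)-3-iodo-5-[(Z)-oct-2-en-1-yl]-2-oxo-5-(triethylsilyloxy)cyclopent-3-en-1-yl]hept-5-enoate | CCCCC/C=C\C[C@@]1(O[Si](CC)(CC)CC)C=C(I)C(=O)[C@@H]1[C@H](/C=C\CCCC(=O)OC)O
A1 | alternative 1 | (−)-quinic acid, (1S,3R,4S,5R)-1,3,4,5-tetrahydroxycyclohexane-1-carboxylic acid | O[C@@H]1C[C@@](O)(C[C@@H](O)[C@H]1O)C(O)=O
A2 | alternative 1 | 2,4-bis(tert-butyldimethylsilyloxy)-5-hydroxy-2-(oct-2-yn-1-yl)cyclopentane-1-carbaldehyde | CCCCCC#CC[C@@]1(O[Si](C)(C)C(C)(C)C)C[C@@H](O[Si](C)(C)C(C)(C)C)[C@@H](O)[C@@H]1C=O
A3 | alternative 2 | 4-(triethylsilyloxy)-4-[2-(4-methoxybenzyloxy)ethyl]-5-[2-(tert-butyldimethylsilyloxy)-1-(triethylsilyloxy)ethyl]-2-(trimethylsilyl)cyclopent-2-en-1-one | COc1ccc(COCC[C@@]2(O[Si](CC)(CC)CC)C=C([Si](C)(C)C)C(=O)[C@@H]2[C@H](CO[Si](C)(C)C(C)(C)C)O[Si](CC)(CC)CC)cc1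
A4 | alternative 3 | 3-(tert-butyldimethylsilyloxy)-3-[(Z)-oct-2-en-1-yl]-2-[2-(tert-butyldimethylsilyloxy)-1-hydroxyethyl]cyclopentan-1-one | CCCCC/C=C\C[C@@]1(O[Si](C)(C)C(C)(C)C)CCC(=O)[C@@H]1[C@H](CO[Si](C)(C)C(C)(C)C)O
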